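Abbreviations: TBS = tert-butyldimethylsilyl, TES = triethylsilyl, TIPS = triisopropylsilyl, TMS = trimethylsilyl; TBSO, TESO and TIPSO are the corresponding silyloxy groups. Atoms are numbered C1 (alkyne CH) to C15 (ethyl CH3). Ring A is the tetrahydrofuran (O1, C4–C7) and ring B the oxocane (ring oxygen O(B), C6–C12).

## The problem

The target 32 is a C15 tribromide in which ring A is cis-fused through the C6–C7 bond to ring B, and the two ether carbons of ring B (C6 and C12) carry their hydrogens on opposite faces. Eight stereocentres must be set (C3, C4, C6, C7, C9, C10, C12, C13), three of them secondary bromides that each sit next to an oxygen-bearing carbon. C12 and C13 are neighbours and can be bought as a pair. C9 is remote from both and needs a reagent. C10 can then be set against C9, C6 against C12 and a C7 substituent, and C7 against C6. C3 and C4 lie outside ring B and again need a reagent. The propargylic C3 bromide (substitution, SN2′, epimerisation), the C10 bromide cis to the free C9 hydroxyl and the C13 bromide (elimination, neighbouring-oxygen participation) will not survive bases, hydrides or Lewis acids, so the C–Br bonds belong at the end and must come from alcohols by inversion. An eight-membered ether is slow to close and prone to transannular reactions. The enabling feature is that C6 and C10 are 1,5-related through C7–C9 while C10 is also tied to O(B) through C11–C12. The eight atoms of ring B are therefore the perimeter of a cyclopenta[b]furan. Cutting the shared C6=C10 bond leaves C6 as a lactone carbonyl (handle for C5 and for oxygenation at C7) and C10 as a ketone (handle for the bromide).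

## Retrosynthesis

**C3–Br and the C9 silyl ether (32 from 31 from 30).** The propargylic bromide is the most fragile group and is cut first, back to the (S)-propargylic alcohol 30; the C9 oxygen stays silylated until the last step so that only one hydroxyl is free when C3 is brominated. The forward reaction must be a clean SN2 displacement at low temperature, and the final desilylation must be non-basic.

**C10–Br and C13–Br (30 from 29 from 28 from 27).** Both bromides are cut to alcohols of opposite configuration and made in one operation from diol 28. Doing this after ring A exists has a reason: O1 then lies on the same face as the C10 leaving group and cannot displace it from the rear. The C3 oxygen is carried as an acetate (27 to 29) because a propargylic bromide would not keep its configuration under the forcing conditions; acetate and alkynylsilane then leave together (29 to 30). The forward step must invert a ring carbinol flanked by a trans silyloxy group.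

**Ring A, bond O1–C4 (27 from 25 from 24).** Cutting O1–C4 gives a C7 alcohol and a C3–C4 epoxide. The other ether bond (O1–C7) would require substitution at a ring carbon of the oxocane. A trans-epoxide opened at C4 with inversion gives the erythro O1/O3 pattern, which the later inversion at C3 converts into the threo O1/Br pattern of the target. Both C3 and C4 thus come from one catalyst-controlled epoxidation of E-enyne 24. The forward step needs exo-selective opening at the carbon remote from the alkyne.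

**Configuration at C7 (24 from 23 from 22).** No skeletal bond is cut here. The C7 oxygen has to be introduced while C6 is still a carbonyl, but it is needed cis to C5. Oxidation to ketone 23 and hydride delivery from the face opposite C5 sets C7 from C6 and makes the route independent of the face chosen in the earlier hydroxylation.

**C2–C3 and the C3=C4 geometry (22 from 21 from 20 from 18).** The enyne is cut at the sp–sp2 bond to E-vinyl iodide 20 and ethynyltrimethylsilane; 20 comes from terminal alkyne 18 by syn-hydrometalation. An olefination of a C4 aldehyde would give E/Z mixtures; this sequence is E-specific.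

**C5–C6 (18 from 17 from 15).** Cutting C5–C6 leads to the ring B oxocarbenium ion (from lactol acetate 17, itself from lactone 15) and an allenylstannane. Three carbons arrive in one step with C5 as CH2. The forward reaction must add anti to the C7 silyloxy group and anti to the C12 side chain; both point the same way.

**C7–O (15 from 14 from 12).** The C7 oxygen is removed to give lactone 12; in the forward sense it enters by enolate oxidation, the only α-position available.

**C10 (12 from 11 from 10).** The protected C10 alcohol is traced to the ketone of keto lactone 10. The reduction is put under catalyst control (C9 branch large, C11 small) and the alcohol is silylated at once, because a free C10 hydroxyl lies across the ring from the lactone carbonyl.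

**Ring B, bond C6=C10 (10 from 8).** Reconnecting the lactone carbon C6 and the ketone carbon C10 as a double bond folds ring B into two five-membered rings, the bicyclic enol ether 8. This removes the medium ring from the problem: 8 has two stereocentres fewer in play and no ring larger than five. The forward reaction is oxidative cleavage of a single, very electron-rich olefin.

**C9 (8 from 7 from 6).** The C9 silyl ether is traced to vinylogous ester 6 by 1,2-reduction; the stereocentre is remote from C12, so the forward reduction has to be catalyst-controlled.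

**C10–C11 and O(B)–C6 (6 from 3 and 4).** The dihydrofuran is cut into cyclopentane-1,3-dione 4 (C6–C10) and epoxide 3 (C11–C15). C-alkylation at the epoxide terminus leaves C12 untouched and places its oxygen where it can condense with a dione carbonyl.

**C12/C13 (3 from 2 from 1).** Epoxy alcohol 2 carries C12 and C13 in the erythro arrangement and is cut to racemic pent-1-en-3-ol 1 by kinetic resolution. The C13 oxygen has the configuration opposite to the final bromide, as the inversion requires.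

## Roads not taken

**Alternative 1: furan–oxyallyl (4+3) cycloaddition.** The cut removes C3–C4 and C7–C8 and treats ring A as the oxygen bridge of a seven-membered carbocycle. In the forward sense furan A1 and the oxyallyl cation generated reductively from 1,1,3,3-tetrabromoacetone A2 would give meso-8-oxabicyclo[3.2.1]oct-6-en-3-one A3 after debromination. Its merits are real: two cheap components, one step, and a 2,5-cis relationship at C4/C7 that is guaranteed by the bridge, whereas the chosen plan builds ring A late and needs three separate stereo-determining operations (C6, C7, C4). Its weak points for this target are that A3 is meso and must be desymmetrised, and that the ketone carbon links C3 and C8, which are not bonded in 32, so the bridge has to be cut again and one arm rebuilt. The C6 oxygen must also be placed on the symmetrical C5=C6 olefin with regio- and facial control. Above all, ring B with C9, C10, C12 and C13 is not addressed. It would have to be closed as an eight-membered ether or by metathesis onto the finished tetrahydrofuran, and the cis-bromohydrin would then be introduced on a ring olefin. Against the better ring A of this road, the chosen plan sets the fact that ring B needs no medium-ring closure and already carries C9, C12 and C13 when it appears.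

**Alternative 2: palladium oxycarbonylative bicyclisation.** Here O1–C7 and C8–C9 are cut, with C9 coming from carbon monoxide A5. Diol A4 would be treated with a divalent palladium catalyst and a copper reoxidant under A5: the C4 hydroxyl adds to the activated olefin, A5 inserts, and the C6 hydroxyl captures the acyl group to give the all-cis lactone A6. This fixes C4, C6 and C7 relative to each other in one step, which is more economical for ring A than steps 9–19 of the chosen plan, and the cis selectivity of such bicyclisations is dependable. The difficulty is what follows. In A6 the C6 oxygen is tied up as a lactone to C9, but in 32 it must be the ether oxygen bonded to C12. The lactone has to be opened, C9 reduced and extended by C10–C13 with three further stereocentres, and then the C6–O–C12 bond closed as an eight-membered ether, the least favourable way to make ring B. The side chain at C4 also arrives as a one-carbon stub. The chosen plan is weaker on ring A but avoids that etherification altogether.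

**Alternative 3: late pyran-to-furan contraction.** The cut is made at O1–C4 and C3–Br together. The ring-expanded pyranol A7, a 10-ethynyl-2,9-dioxabicyclo[6.4.0]dodecan-11-ol already carrying both ring B bromides, would be activated at C4 as its triflate. O1 displaces the triflate to form a bicyclic oxonium ion, and external bromide opens it at the propargylic carbon to give the 9-O-TBS ether of the target, A8. This is attractive: ring A and the C3 bromide are made in one stereospecific event (two inversions), and the oxygen participation that threatens step 23 of the chosen plan is turned into the productive pathway. It is a better endgame on paper. Its costs are that A7 is as complex as the target and leaves ring B, C9–C13 and a stereodefined pyranol to be solved by other means; that bromide may open the oxonium ion at C4 instead of C3; and that two secondary bromides must survive triflation. The chosen plan pays one more step at C3 and accepts the participation risk, but it supplies the whole ring B framework that this idea presupposes.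

Key step: step 6

Assumption: both tartrate enantiomers, the (S)-CBS oxazaborolidine, the L-fructose-derived dioxirane precursor, allenyltributylstannane and Cp2Zr(H)Cl are taken as purchasable.

## Route

Step 1
Reactants: 1 (±)-pent-1-en-3-ol
Product: 2 (2S,3R)-1,2-epoxypentan-3-ol
Conditions: Ti(OiPr)4 (0.15 equiv), D-(−)-diisopropyl tartrate (0.2 equiv), t-BuOOH (0.45 equiv), 4 Å MS, CH2Cl2, −20 °C
Reagents that add atoms: tert-butyl hydroperoxide, CC(C)(C)OO
Why: Sharpless kinetic resolution: with the D-tartrate the (R)-alcohol is epoxidised fast and from the face that gives the erythro epoxy alcohol, so C12 (S) and C13 (R) are set together; the (S)-alcohol is left behind and conversion is held below half.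

Step 2
Reactants: 2 (2S,3R)-1,2-epoxypentan-3-ol
Product: 3 tert-butyl(dimethyl){(1R)-1-[(2S)-oxiran-2-yl]propoxy}silane
Conditions: TBSCl, imidazole, DMF, 0 °C → rt
Reagents that add atoms: tert-butyldimethylsilyl chloride, CC(C)(C)[Si](C)(C)Cl
Why: Standard silylation of a secondary alcohol; it also makes the small epoxy alcohol easy to isolate and blocks the C13 oxygen until step 20.

Step 3
Reactants: 3 tert-butyl(dimethyl){(1R)-1-[(2S)-oxiran-2-yl]propoxy}silane; 4 cyclopentane-1,3-dione
Product: 6 (2S)-2-[(1R)-1-(TBSO)propyl]-2,3,5,6-tetrahydro-4H-cyclopenta[b]furan-4-one, via hydroxyalkyl dione 5 (not isolated)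
Conditions: 4 (2 equiv), K2CO3 (0.5 equiv), EtOH–H2O, 70 °C; then pyridinium p-toluenesulfonate, toluene, reflux (−H2O)
Reagents that add atoms: none
Why: C-alkylation of the dione enolate at the unhindered epoxide terminus (SN2, C12 untouched) followed by hemiketalisation and dehydration (cyclodehydration) to the vinylogous ester, a known way from cyclic 1,3-diones and epoxides to fused dihydrofuranones. The excess of acidic dione keeps the C12 oxygen protonated so the neighbouring silyl group should not migrate.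

Step 4
Reactants: 6 (2S)-2-[(1R)-1-(TBSO)propyl]-2,3,5,6-tetrahydro-4H-cyclopenta[b]furan-4-one
Product: 7 (2S,4R)-2-[(1R)-1-(TBSO)propyl]-3,4,5,6-tetrahydro-2H-cyclopenta[b]furan-4-ol
Conditions: (S)-2-methyl-CBS-oxazaborolidine [(3aS)-1-methyl-3,3-diphenylhexahydropyrrolo[1,2-c][1,3,2]oxazaborole] (0.5 equiv), BH3·SMe2, THF, −20 → 0 °C; MeOH, aq NaHCO3
Reagents that add atoms: none
Why: CBS 1,2-reduction: the substituted olefinic carbon acts as the large group and the ring CH2 as the small one, so the (S)-catalyst should deliver hydride to give the 4R alcohol (C9) irrespective of the remote C2 centre. Work-up is kept basic because the product is an allylic alcohol conjugated to an enol ether and ionises easily.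

Step 5
Reactants: 7 (2S,4R)-2-[(1R)-1-(TBSO)propyl]-3,4,5,6-tetrahydro-2H-cyclopenta[b]furan-4-ol
Product: 8 (2S,4R)-2-[(1R)-1-(TBSO)propyl]-4-(TIPSO)-3,4,5,6-tetrahydro-2H-cyclopenta[b]furan
Conditions: TIPSOTf, 2,6-lutidine, CH2Cl2, −78 °C
Reagents that add atoms: triisopropylsilyl triflate, CC(C)[Si](C(C)C)(C(C)C)OS(=O)(=O)C(F)(F)F
Why: Silylation with a silyl triflate under excess hindered base at low temperature is fast enough to outrun ionisation of the allylic alcohol; the bulky TIPS group is chosen to outlast the two TBS ethers in step 20.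

Step 6
Reactants: 8 (2S,4R)-2-[(1R)-1-(TBSO)propyl]-4-(TIPSO)-3,4,5,6-tetrahydro-2H-cyclopenta[b]furan
Product: 10 (5R,8S)-8-[(1R)-1-(TBSO)propyl]-5-(TIPSO)oxocane-2,6-dione, via methoxy hydroperoxide 9 (not isolated)
Conditions: O3 (1 equiv, Sudan Red 7B end point), NaHCO3, CH2Cl2–MeOH 4:1, −78 °C; then PPh3, −78 °C → rt
Reagents that add atoms: ozone, [O-][O+]=O
Why: Ozone adds as a 1,3-dipole to the tetrasubstituted enol-ether double bond C6=C10, and the primary ozonide fragments so that the oxygen-bearing carbon C6 leaves as the lactone carbonyl and C10 as a carbonyl oxide. Methanol traps the carbonyl oxide as methoxy hydroperoxide 9, which PPh3 reduces to the hemiketal and hence the C10 ketone. The closest known reaction type is the oxidative cleavage of the ring-fusion double bond of bicyclic enol ethers to medium-ring keto lactones. Ring B is not closed by a cyclisation: it appears as the perimeter when the bond shared by the dihydrofuran and the cyclopentene is removed, so no medium-ring entropy or transannular strain has to be overcome in a bond-forming step. No stereocentre is created. The step needs chemoselectivity and preservation of C9 and C12: the enol ether is the only olefin and reacts far faster than any C–H or silyl ether, the end-point dye prevents excess ozone, and the bicarbonate buffer protects the allylic TIPS ether before cleavage and the α-silyloxy ketone (C9) after it. C12 is two bonds away from any reacting centre and is not at risk.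

Step 7
Reactants: 10 (5R,8S)-8-[(1R)-1-(TBSO)propyl]-5-(TIPSO)oxocane-2,6-dione
Product: 11 (5R,6R,8S)-8-[(1R)-1-(TBSO)propyl]-6-hydroxy-5-(TIPSO)oxocan-2-one
Conditions: (S)-2-methyl-CBS-oxazaborolidine [(3aS)-1-methyl-3,3-diphenylhexahydropyrrolo[1,2-c][1,3,2]oxazaborole] (1 equiv), BH3·SMe2 (0.7 equiv), THF, −30 °C; MeOH
Reagents that add atoms: none
Why: CBS reduction of the ketone in the presence of the less reactive lactone: the branched C9 side is the large group and C11 the small one, so the (S)-catalyst should give the 6R alcohol (C10), trans to the C9 silyloxy group. The product is not stored, since a free hydroxyl 1,5 to the lactone carbonyl could translactonise.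

Step 8
Reactants: 11 (5R,6R,8S)-8-[(1R)-1-(TBSO)propyl]-6-hydroxy-5-(TIPSO)oxocan-2-one
Product: 12 (5R,6R,8S)-6-(TBSO)-8-[(1R)-1-(TBSO)propyl]-5-(TIPSO)oxocan-2-one
Conditions: TBSOTf, 2,6-lutidine, CH2Cl2, −78 °C (crude 11)
Reagents that add atoms: tert-butyldimethylsilyl triflate, CC(C)(C)[Si](C)(C)OS(=O)(=O)C(F)(F)F
Why: Immediate low-temperature silylation removes the nucleophilic hydroxyl; C10 and C13 now carry the same group and can be unmasked together.

Step 9
Reactants: 12 (5R,6R,8S)-6-(TBSO)-8-[(1R)-1-(TBSO)propyl]-5-(TIPSO)oxocan-2-one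
Product: 14 (3S,5R,6R,8S)-6-(TBSO)-8-[(1R)-1-(TBSO)propyl]-3-hydroxy-5-(TIPSO)oxocan-2-one, via potassium enolate 13 (not isolated)
Conditions: KN(SiMe3)2, THF, −78 °C; then 2-(phenylsulfonyl)-3-phenyloxaziridine, −78 °C; AcOH
Reagents that add atoms: 2-(phenylsulfonyl)-3-phenyloxaziridine, O=S(=O)(N1OC1c1ccccc1)c1ccccc1
Why: Enolate oxidation with an N-sulfonyloxaziridine at the only enolisable position (C7); peripheral attack on the eight-membered lactone enolate is expected on the face cis to the C12 side chain (3S). This centre is reset in step 17, so incomplete selectivity here is tolerable.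

Step 10
Reactants: 14 (3S,5R,6R,8S)-6-(TBSO)-8-[(1R)-1-(TBSO)propyl]-3-hydroxy-5-(TIPSO)oxocan-2-one
Product: 15 (3S,5R,6R,8S)-6-(TBSO)-8-[(1R)-1-(TBSO)propyl]-3-(TESO)-5-(TIPSO)oxocan-2-one
Conditions: Et3SiCl, imidazole, DMF, 0 °C
Reagents that add atoms: chlorotriethylsilane, CC[Si](Cl)(CC)CC
Why: Silylation; TES is the most labile of the four silyl ethers and can be removed alone in step 15.

Step 11
Reactants: 15 (3S,5R,6R,8S)-6-(TBSO)-8-[(1R)-1-(TBSO)propyl]-3-(TESO)-5-(TIPSO)oxocan-2-one
Product: 17 (3S,5R,6R,8S)-6-(TBSO)-8-[(1R)-1-(TBSO)propyl]-3-(TESO)-5-(TIPSO)oxocan-2-yl acetate (both C2 epimers), via aluminium lactolate 16 (not isolated)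
Conditions: i-Bu2AlH, CH2Cl2, −78 °C; then pyridine, 4-(dimethylamino)pyridine, Ac2O, −78 → 0 °C
Reagents that add atoms: acetic anhydride, CC(=O)OC(C)=O
Why: Reductive acetylation of a lactone: the tetrahedral aluminium lactolate is stable at −78 °C and is acetylated before it can open to the hydroxy aldehyde, which an eight-membered lactol would otherwise do.

Step 12
Reactants: 17 (3S,5R,6R,8S)-6-(TBSO)-8-[(1R)-1-(TBSO)propyl]-3-(TESO)-5-(TIPSO)oxocan-2-yl acetate
Product: 18 (2R,3S,5R,6R,8S)-6-(TBSO)-8-[(1R)-1-(TBSO)propyl]-2-(prop-2-yn-1-yl)-3-(TESO)-5-(TIPSO)oxocane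
Conditions: allenyltributylstannane, BF3·OEt2, CH2Cl2, −78 → −40 °C
Reagents that add atoms: allenyltributylstannane, C=C=C[Sn](CCCC)(CCCC)CCCC
Why: Lewis-acid ionisation to the ring B oxocarbenium ion and SE2′ attack by the allenylstannane (C-glycosylation type) gives the propargyl group with C5 as CH2. The nucleophile should enter anti to the adjacent C7 silyloxy group and anti to the C12 side chain across the ring oxygen, which both lie on the same face, setting C6 (2R).

Step 13
Reactants: 18 (2R,3S,5R,6R,8S)-6-(TBSO)-8-[(1R)-1-(TBSO)propyl]-2-(prop-2-yn-1-yl)-3-(TESO)-5-(TIPSO)oxocane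
Product: 20 (2R,3S,5R,6R,8S)-6-(TBSO)-8-[(1R)-1-(TBSO)propyl]-2-[(2E)-3-iodoprop-2-en-1-yl]-3-(TESO)-5-(TIPSO)oxocane, via alkenylzirconocene 19 (not isolated)
Conditions: Cp2Zr(H)Cl, THF, rt; then I2, 0 °C
Reagents that add atoms: iodine, II
Why: Hydrozirconation adds Zr–H syn across the terminal alkyne with zirconium at the terminus, and iodinolysis proceeds with retention, so the E-vinyl iodide is the only isomer expected.

Step 14
Reactants: 20 (2R,3S,5R,6R,8S)-6-(TBSO)-8-[(1R)-1-(TBSO)propyl]-2-[(2E)-3-iodoprop-2-en-1-yl]-3-(TESO)-5-(TIPSO)oxocane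
Product: 21 (2R,3S,5R,6R,8S)-6-(TBSO)-8-[(1R)-1-(TBSO)propyl]-3-(TESO)-5-(TIPSO)-2-[(2E)-5-(trimethylsilyl)pent-2-en-4-yn-1-yl]oxocane
Conditions: ethynyltrimethylsilane, Pd(PPh3)2Cl2 (5 mol %), CuI (10 mol %), Et3N, THF, rt
Reagents that add atoms: ethynyltrimethylsilane, C#C[Si](C)(C)C
Why: Sonogashira coupling of a vinyl iodide proceeds at room temperature with retention of the E geometry and brings in C1 and C2.

Step 15
Reactants: 21 (2R,3S,5R,6R,8S)-6-(TBSO)-8-[(1R)-1-(TBSO)propyl]-3-(TESO)-5-(TIPSO)-2-[(2E)-5-(trimethylsilyl)pent-2-en-4-yn-1-yl]oxocane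
Product: 22 (2R,3S,5R,6R,8S)-6-(TBSO)-8-[(1R)-1-(TBSO)propyl]-5-(TIPSO)-2-[(2E)-5-(trimethylsilyl)pent-2-en-4-yn-1-yl]oxocan-3-ol
Conditions: pyridinium p-toluenesulfonate, MeOH–CH2Cl2, 0 °C
Reagents that add atoms: none
Why: Mild acidic methanolysis cleaves the TES ether selectively; secondary TBS and TIPS ethers and the alkynylsilane are stable under these conditions.

Step 16
Reactants: 22 (2R,3S,5R,6R,8S)-6-(TBSO)-8-[(1R)-1-(TBSO)propyl]-5-(TIPSO)-2-[(2E)-5-(trimethylsilyl)pent-2-en-4-yn-1-yl]oxocan-3-ol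
Product: 23 (2R,5R,6R,8S)-6-(TBSO)-8-[(1R)-1-(TBSO)propyl]-5-(TIPSO)-2-[(2E)-5-(trimethylsilyl)pent-2-en-4-yn-1-yl]oxocan-3-one
Conditions: Dess–Martin periodinane, NaHCO3, CH2Cl2, 0 °C → rt
Reagents that add atoms: none
Why: Buffered Dess–Martin oxidation is neutral, so the C6 centre next to the new ketone should not epimerise.

Step 17
Reactants: 23 (2R,5R,6R,8S)-6-(TBSO)-8-[(1R)-1-(TBSO)propyl]-5-(TIPSO)-2-[(2E)-5-(trimethylsilyl)pent-2-en-4-yn-1-yl]oxocan-3-one
Product: 24 (2R,3R,5R,6R,8S)-6-(TBSO)-8-[(1R)-1-(TBSO)propyl]-5-(TIPSO)-2-[(2E)-5-(trimethylsilyl)pent-2-en-4-yn-1-yl]oxocan-3-ol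
Conditions: LiBH(s-Bu)3, THF, −78 °C
Reagents that add atoms: none
Why: The bulky borohydride should approach the ketone from the face opposite the adjacent C6 side chain (the usual outcome for 2-substituted 3-oxo cyclic ethers), giving the 2,3-cis alcohol; C7 is thereby set from C6 with its oxygen on the face needed for ring A.

Step 18
Reactants: 24 (2R,3R,5R,6R,8S)-6-(TBSO)-8-[(1R)-1-(TBSO)propyl]-5-(TIPSO)-2-[(2E)-5-(trimethylsilyl)pent-2-en-4-yn-1-yl]oxocan-3-ol
Product: 25 (2R,3R,5R,6R,8S)-6-(TBSO)-8-[(1R)-1-(TBSO)propyl]-5-(TIPSO)-2-{[(2S,3S)-3-[(trimethylsilyl)ethynyl]oxiran-2-yl]methyl}oxocan-3-ol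
Conditions: 1,2:4,5-di-O-isopropylidene-β-L-erythro-2,3-hexodiulo-2,6-pyranose (0.5 equiv), KHSO5 (as 2KHSO5·KHSO4·K2SO4), K2CO3, Bu4NHSO4, Na2B4O7–Na2EDTA buffer, MeCN–CH2(OMe)2–H2O, 0 °C
Reagents that add atoms: potassium peroxymonosulfate, [K+].[O-]S(=O)(=O)OO
Why: Shi epoxidation: the chiral dioxirane transfers oxygen through a spiro transition state, and trans-enynes are good substrates in which only the olefin reacts. The L-fructose-derived ketone is the enantiomer that should give the (S,S)-oxirane, setting C3 and C4 by catalyst control.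

Step 19
Reactants: 25 (2R,3R,5R,6R,8S)-6-(TBSO)-8-[(1R)-1-(TBSO)propyl]-5-(TIPSO)-2-{[(2S,3S)-3-[(trimethylsilyl)ethynyl]oxiran-2-yl]methyl}oxocan-3-ol
Product: 27 (1S)-1-[(1R,3S,5R,6R,8R,10R)-5-(TBSO)-3-[(1R)-1-(TBSO)propyl]-6-(TIPSO)-2,9-dioxabicyclo[6.3.0]undecan-10-yl]-3-(trimethylsilyl)prop-2-yn-1-yl acetate, via propargylic alcohol 26 (not isolated)
Conditions: (±)-10-camphorsulfonic acid (0.1 equiv), CH2Cl2, 0 °C; then pyridine, Ac2O, 4-(dimethylamino)pyridine, rt
Reagents that add atoms: acetic anhydride, CC(=O)OC(C)=O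
Why: Acid-catalysed 5-exo opening of the epoxide by the C7 hydroxyl at C4 (inversion, giving 4R) closes ring A cis-fused and leaves the C3 oxygen with retention (3S); the electron-withdrawing alkyne disfavours the endo mode at the propargylic carbon. Acetylation in the same flask protects the propargylic alcohol for steps 20 and 21.

Step 20
Reactants: 27 (1S)-1-[(1R,3S,5R,6R,8R,10R)-5-(TBSO)-3-[(1R)-1-(TBSO)propyl]-6-(TIPSO)-2,9-dioxabicyclo[6.3.0]undecan-10-yl]-3-(trimethylsilyl)prop-2-yn-1-yl acetate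
Product: 28 (1S)-1-[(1R,3S,5R,6R,8R,10R)-5-hydroxy-3-[(1R)-1-hydroxypropyl]-6-(TIPSO)-2,9-dioxabicyclo[6.3.0]undecan-10-yl]-3-(trimethylsilyl)prop-2-yn-1-yl acetate
Conditions: HF·pyridine, pyridine, THF, 0 °C → rt
Reagents that add atoms: none
Why: Buffered HF·pyridine cleaves the two secondary TBS ethers while the bulkier TIPS ether and the acetate remain; loss of the alkynyl TMS group here would be harmless because it is removed in step 22.

Step 21
Reactants: 28 (1S)-1-[(1R,3S,5R,6R,8R,10R)-5-hydroxy-3-[(1R)-1-hydroxypropyl]-6-(TIPSO)-2,9-dioxabicyclo[6.3.0]undecan-10-yl]-3-(trimethylsilyl)prop-2-yn-1-yl acetate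
Product: 29 (1S)-1-[(1R,3S,5S,6R,8R,10R)-5-bromo-3-[(1S)-1-bromopropyl]-6-(TIPSO)-2,9-dioxabicyclo[6.3.0]undecan-10-yl]-3-(trimethylsilyl)prop-2-yn-1-yl acetate
Conditions: CBr4, P(n-C8H17)3, toluene, 70 °C
Reagents that add atoms: carbon tetrabromide, BrC(Br)(Br)Br
Why: Appel-type bromination through alkoxyphosphonium ions with SN2 inversion at both carbinols, the standard way to place secondary bromides next to ether carbons; C10 becomes S (bromide cis to the C9 oxygen) and C13 becomes S. O1 lies on the face of the C10 leaving group and the silyl ether at C9 does not participate.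

Step 22
Reactants: 29 (1S)-1-[(1R,3S,5S,6R,8R,10R)-5-bromo-3-[(1S)-1-bromopropyl]-6-(TIPSO)-2,9-dioxabicyclo[6.3.0]undecan-10-yl]-3-(trimethylsilyl)prop-2-yn-1-yl acetate
Product: 30 (1S)-1-[(1R,3S,5S,6R,8R,10R)-5-bromo-3-[(1S)-1-bromopropyl]-6-(TIPSO)-2,9-dioxabicyclo[6.3.0]undecan-10-yl]prop-2-yn-1-ol
Conditions: K2CO3, MeOH, 0 °C
Reagents that add atoms: none
Why: Methanolysis removes the acetate and the alkynyl TMS group in one operation; cold carbonate in methanol is mild enough for secondary alkyl bromides.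

Step 23
Reactants: 30 (1S)-1-[(1R,3S,5S,6R,8R,10R)-5-bromo-3-[(1S)-1-bromopropyl]-6-(TIPSO)-2,9-dioxabicyclo[6.3.0]undecan-10-yl]prop-2-yn-1-ol
Product: 31 {[(1R,3S,5S,6R,8R,10R)-5-bromo-10-[(1R)-1-bromoprop-2-yn-1-yl]-3-[(1S)-1-bromopropyl]-2,9-dioxabicyclo[6.3.0]undecan-6-yl]oxy}tri(propan-2-yl)silane
Conditions: CBr4, PPh3, CH2Cl2, 0 °C
Reagents that add atoms: carbon tetrabromide, BrC(Br)(Br)Br
Why: Appel bromination of a propargylic alcohol with inversion (3S to 3R); the low temperature and short exposure are meant to suppress SN2′ formation of a bromoallene, bromide exchange and participation by O1.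

Step 24
Reactants: 31 {[(1R,3S,5S,6R,8R,10R)-5-bromo-10-[(1R)-1-bromoprop-2-yn-1-yl]-3-[(1S)-1-bromopropyl]-2,9-dioxabicyclo[6.3.0]undecan-6-yl]oxy}tri(propan-2-yl)silane
Product: 32 (1R,3S,5S,6R,8R,10R)-5-bromo-10-[(1R)-1-bromoprop-2-yn-1-yl]-3-[(1S)-1-bromopropyl]-2,9-dioxabicyclo[6.3.0]undecan-6-ol
Conditions: HF·pyridine, THF, rt
Reagents that add atoms: none
Why: Acidic fluoride cleaves the TIPS ether without the basicity of ammonium fluorides, so the three bromides and the terminal alkyne should survive; no stereocentre is touched.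

## Compound list

1 | (±)-pent-1-en-3-ol | C=CC(O)CC | starting material
2 | (2S,3R)-1,2-epoxypentan-3-ol | CC[C@@H](O)[C@@H]1CO1 | intermediate
3 | tert-butyl(dimethyl){(1R)-1-[(2S)-oxiran-2-yl]propoxy}silane | CC[C@@H](O[Si](C)(C)C(C)(C)C)[C@@H]1CO1 | intermediate
4 | cyclopentane-1,3-dione | O=C1CCC(=O)C1 | starting material
5 | 2-[(2S,3R)-3-(TBSO)-2-hydroxypentyl]cyclopentane-1,3-dione | CC[C@@H](O[Si](C)(C)C(C)(C)C)[C@@H](O)CC1C(=O)CCC1=O | intermediate (not isolated)
6 | (2S)-2-[(1R)-1-(TBSO)propyl]-2,3,5,6-tetrahydro-4H-cyclopenta[b]furan-4-one | CC[C@@H](O[Si](C)(C)C(C)(C)C)[C@@H]1CC2=C(O1)CCC2=O | intermediate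
7 | (2S,4R)-2-[(1R)-1-(TBSO)propyl]-3,4,5,6-tetrahydro-2H-cyclopenta[b]furan-4-ol | CC[C@@H](O[Si](C)(C)C(C)(C)C)[C@@H]1CC2=C(O1)CC[C@H]2O | intermediate
8 | (2S,4R)-2-[(1R)-1-(TBSO)propyl]-4-(TIPSO)-3,4,5,6-tetrahydro-2H-cyclopenta[b]furan | CC[C@@H](O[Si](C)(C)C(C)(C)C)[C@@H]1CC2=C(O1)CC[C@H]2O[Si](C(C)C)(C(C)C)C(C)C | intermediate (key-step precursor)
9 | (5R,8S)-8-[(1R)-1-(TBSO)propyl]-6-hydroperoxy-6-methoxy-5-(TIPSO)oxocan-2-one (C6 epimers) | CC[C@@H](O[Si](C)(C)C(C)(C)C)[C@@H]1CC(OC)(OO)[C@H](O[Si](C(C)C)(C(C)C)C(C)C)CCC(=O)O1 | intermediate (not isolated)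
10 | (5R,8S)-8-[(1R)-1-(TBSO)propyl]-5-(TIPSO)oxocane-2,6-dione | CC[C@@H](O[Si](C)(C)C(C)(C)C)[C@@H]1CC(=O)[C@H](O[Si](C(C)C)(C(C)C)C(C)C)CCC(=O)O1 | intermediate (key-step product)
11 | (5R,6R,8S)-8-[(1R)-1-(TBSO)propyl]-6-hydroxy-5-(TIPSO)oxocan-2-one | CC[C@@H](O[Si](C)(C)C(C)(C)C)[C@@H]1C[C@@H](O)[C@H](O[Si](C(C)C)(C(C)C)C(C)C)CCC(=O)O1 | intermediate
12 | (5R,6R,8S)-6-(TBSO)-8-[(1R)-1-(TBSO)propyl]-5-(TIPSO)oxocan-2-one | CC[C@@H](O[Si](C)(C)C(C)(C)C)[C@@H]1C[C@@H](O[Si](C)(C)C(C)(C)C)[C@H](O[Si](C(C)C)(C(C)C)C(C)C)CCC(=O)O1 | intermediate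
13 | potassium enolate of 12 | CC[C@@H](O[Si](C)(C)C(C)(C)C)[C@@H]1C[C@@H](O[Si](C)(C)C(C)(C)C)[C@H](O[Si](C(C)C)(C(C)C)C(C)C)CC=C([O-])O1.[K+] | intermediate (not isolated)
14 | (3S,5R,6R,8S)-6-(TBSO)-8-[(1R)-1-(TBSO)propyl]-3-hydroxy-5-(TIPSO)oxocan-2-one | CC[C@@H](O[Si](C)(C)C(C)(C)C)[C@@H]1C[C@@H](O[Si](C)(C)C(C)(C)C)[C@H](O[Si](C(C)C)(C(C)C)C(C)C)C[C@H](O)C(=O)O1 | intermediate
15 | (3S,5R,6R,8S)-6-(TBSO)-8-[(1R)-1-(TBSO)propyl]-3-(TESO)-5-(TIPSO)oxocan-2-one | CC[C@@H](O[Si](C)(C)C(C)(C)C)[C@@H]1C[C@@H](O[Si](C)(C)C(C)(C)C)[C@H](O[Si](C(C)C)(C(C)C)C(C)C)C[C@H](O[Si](CC)(CC)CC)C(=O)O1 | intermediate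
16 | diisobutylaluminium lactolate of 15 (C2 epimers) | CC[C@@H](O[Si](C)(C)C(C)(C)C)[C@@H]1C[C@@H](O[Si](C)(C)C(C)(C)C)[C@H](O[Si](C(C)C)(C(C)C)C(C)C)C[C@H](O[Si](CC)(CC)CC)C(O[Al](CC(C)C)CC(C)C)O1 | intermediate (not isolated)
17 | (3S,5R,6R,8S)-6-(TBSO)-8-[(1R)-1-(TBSO)propyl]-3-(TESO)-5-(TIPSO)oxocan-2-yl acetate (C2 epimers) | CC[C@@H](O[Si](C)(C)C(C)(C)C)[C@@H]1C[C@@H](O[Si](C)(C)C(C)(C)C)[C@H](O[Si](C(C)C)(C(C)C)C(C)C)C[C@H](O[Si](CC)(CC)CC)C(OC(C)=O)O1 | intermediate
18 | (2R,3S,5R,6R,8S)-6-(TBSO)-8-[(1R)-1-(TBSO)propyl]-2-(prop-2-yn-1-yl)-3-(TESO)-5-(TIPSO)oxocane | CC[C@@H](O[Si](C)(C)C(C)(C)C)[C@@H]1C[C@@H](O[Si](C)(C)C(C)(C)C)[C@H](O[Si](C(C)C)(C(C)C)C(C)C)C[C@H](O[Si](CC)(CC)CC)[C@@H](CC#C)O1 | intermediate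
19 | (E)-alkenyl(chloro)zirconocene from 18 | CC[C@@H](O[Si](C)(C)C(C)(C)C)[C@@H]1C[C@@H](O[Si](C)(C)C(C)(C)C)[C@H](O[Si](C(C)C)(C(C)C)C(C)C)C[C@H](O[Si](CC)(CC)CC)[C@@H](C/C=C/[Zr](Cl)(C2C=CC=C2)C2C=CC=C2)O1 | intermediate (not isolated)
20 | (2R,3S,5R,6R,8S)-6-(TBSO)-8-[(1R)-1-(TBSO)propyl]-2-[(2E)-3-iodoprop-2-en-1-yl]-3-(TESO)-5-(TIPSO)oxocane | CC[C@@H](O[Si](C)(C)C(C)(C)C)[C@@H]1C[C@@H](O[Si](C)(C)C(C)(C)C)[C@H](O[Si](C(C)C)(C(C)C)C(C)C)C[C@H](O[Si](CC)(CC)CC)[C@@H](C/C=C/I)O1 | intermediate
21 | (2R,3S,5R,6R,8S)-6-(TBSO)-8-[(1R)-1-(TBSO)propyl]-3-(TESO)-5-(TIPSO)-2-[(2E)-5-(trimethylsilyl)pent-2-en-4-yn-1-yl]oxocane | CC[C@@H](O[Si](C)(C)C(C)(C)C)[C@@H]1C[C@@H](O[Si](C)(C)C(C)(C)C)[C@H](O[Si](C(C)C)(C(C)C)C(C)C)C[C@H](O[Si](CC)(CC)CC)[C@@H](C/C=C/C#C[Si](C)(C)C)O1 | intermediate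
22 | (2R,3S,5R,6R,8S)-6-(TBSO)-8-[(1R)-1-(TBSO)propyl]-5-(TIPSO)-2-[(2E)-5-(trimethylsilyl)pent-2-en-4-yn-1-yl]oxocan-3-ol | CC[C@@H](O[Si](C)(C)C(C)(C)C)[C@@H]1C[C@@H](O[Si](C)(C)C(C)(C)C)[C@H](O[Si](C(C)C)(C(C)C)C(C)C)C[C@H](O)[C@@H](C/C=C/C#C[Si](C)(C)C)O1 | intermediate
23 | (2R,5R,6R,8S)-6-(TBSO)-8-[(1R)-1-(TBSO)propyl]-5-(TIPSO)-2-[(2E)-5-(trimethylsilyl)pent-2-en-4-yn-1-yl]oxocan-3-one | CC[C@@H](O[Si](C)(C)C(C)(C)C)[C@@H]1C[C@@H](O[Si](C)(C)C(C)(C)C)[C@H](O[Si](C(C)C)(C(C)C)C(C)C)CC(=O)[C@@H](C/C=C/C#C[Si](C)(C)C)O1 | intermediate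
24 | (2R,3R,5R,6R,8S)-6-(TBSO)-8-[(1R)-1-(TBSO)propyl]-5-(TIPSO)-2-[(2E)-5-(trimethylsilyl)pent-2-en-4-yn-1-yl]oxocan-3-ol | CC[C@@H](O[Si](C)(C)C(C)(C)C)[C@@H]1C[C@@H](O[Si](C)(C)C(C)(C)C)[C@H](O[Si](C(C)C)(C(C)C)C(C)C)C[C@@H](O)[C@@H](C/C=C/C#C[Si](C)(C)C)O1 | intermediate
25 | (2R,3R,5R,6R,8S)-6-(TBSO)-8-[(1R)-1-(TBSO)propyl]-5-(TIPSO)-2-{[(2S,3S)-3-[(trimethylsilyl)ethynyl]oxiran-2-yl]methyl}oxocan-3-ol | CC[C@@H](O[Si](C)(C)C(C)(C)C)[C@@H]1C[C@@H](O[Si](C)(C)C(C)(C)C)[C@H](O[Si](C(C)C)(C(C)C)C(C)C)C[C@@H](O)[C@@H](C[C@@H]2O[C@H]2C#C[Si](C)(C)C)O1 | intermediate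
26 | (1S)-1-[(1R,3S,5R,6R,8R,10R)-5-(TBSO)-3-[(1R)-1-(TBSO)propyl]-6-(TIPSO)-2,9-dioxabicyclo[6.3.0]undecan-10-yl]-3-(trimethylsilyl)prop-2-yn-1-ol | C[Si](C)(C)C#C[C@H](O)[C@H]1C[C@H]2O[C@H]([C@H](O[Si](C)(C)C(C)(C)C)CC)C[C@@H](O[Si](C)(C)C(C)(C)C)[C@H](O[Si](C(C)C)(C(C)C)C(C)C)C[C@H]2O1 | intermediate (not isolated)
27 | (1S)-1-[(1R,3S,5R,6R,8R,10R)-5-(TBSO)-3-[(1R)-1-(TBSO)propyl]-6-(TIPSO)-2,9-dioxabicyclo[6.3.0]undecan-10-yl]-3-(trimethylsilyl)prop-2-yn-1-yl acetate | C[Si](C)(C)C#C[C@H](OC(C)=O)[C@H]1C[C@H]2O[C@H]([C@H](O[Si](C)(C)C(C)(C)C)CC)C[C@@H](O[Si](C)(C)C(C)(C)C)[C@H](O[Si](C(C)C)(C(C)C)C(C)C)C[C@H]2O1 | intermediate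
28 | (1S)-1-[(1R,3S,5R,6R,8R,10R)-5-hydroxy-3-[(1R)-1-hydroxypropyl]-6-(TIPSO)-2,9-dioxabicyclo[6.3.0]undecan-10-yl]-3-(trimethylsilyl)prop-2-yn-1-yl acetate | C[Si](C)(C)C#C[C@H](OC(C)=O)[C@H]1C[C@H]2O[C@H]([C@H](O)CC)C[C@@H](O)[C@H](O[Si](C(C)C)(C(C)C)C(C)C)C[C@H]2O1 | intermediate
29 | (1S)-1-[(1R,3S,5S,6R,8R,10R)-5-bromo-3-[(1S)-1-bromopropyl]-6-(TIPSO)-2,9-dioxabicyclo[6.3.0]undecan-10-yl]-3-(trimethylsilyl)prop-2-yn-1-yl acetate | C[Si](C)(C)C#C[C@H](OC(C)=O)[C@H]1C[C@H]2O[C@H]([C@@H](Br)CC)C[C@H](Br)[C@H](O[Si](C(C)C)(C(C)C)C(C)C)C[C@H]2O1 | intermediate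
30 | (1S)-1-[(1R,3S,5S,6R,8R,10R)-5-bromo-3-[(1S)-1-bromopropyl]-6-(TIPSO)-2,9-dioxabicyclo[6.3.0]undecan-10-yl]prop-2-yn-1-ol | C#C[C@H](O)[C@H]1C[C@H]2O[C@H]([C@@H](Br)CC)C[C@H](Br)[C@H](O[Si](C(C)C)(C(C)C)C(C)C)C[C@H]2O1 | intermediate
31 | {[(1R,3S,5S,6R,8R,10R)-5-bromo-10-[(1R)-1-bromoprop-2-yn-1-yl]-3-[(1S)-1-bromopropyl]-2,9-dioxabicyclo[6.3.0]undecan-6-yl]oxy}tri(propan-2-yl)silane | C#C[C@@H](Br)[C@H]1C[C@H]2O[C@H]([C@@H](Br)CC)C[C@H](Br)[C@H](O[Si](C(C)C)(C(C)C)C(C)C)C[C@H]2O1 | intermediate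
32 | (1R,3S,5S,6R,8R,10R)-5-bromo-10-[(1R)-1-bromoprop-2-yn-1-yl]-3-[(1S)-1-bromopropyl]-2,9-dioxabicyclo[6.3.0]undecan-6-ol | C#C[C@@H](Br)[C@H]1C[C@H]2O[C@H]([C@@H](Br)CC)C[C@H](Br)[C@H](O)C[C@H]2O1 | target

## Step count and least certain steps

Total step count: 24. Longest linear sequence: 24 steps (from 1; dione 4 enters at step 3).

**Step 6 (key step).** What may go wrong: oxidation beyond the enol ether if ozone is overdosed, acid-promoted ionisation of the allylic silyl ether before cleavage, or epimerisation at C9 next to the new ketone during work-up. Fallback, from 8 back to 10: dihydroxylation of the enol ether (OsO4 cat., N-methylmorpholine N-oxide, pyridine, acetone–water) to the cis-diol (2S,4R)-2-[(1R)-1-(TBSO)propyl]-4-(TIPSO)hexahydro-2H-cyclopenta[b]furan-3a,6a-diol F1, then glycol cleavage of the hemiketal diol with Pb(OAc)4 and K2CO3 in CH2Cl2 at −20 °C. This cuts the same C6–C10 bond in two mild steps without a peroxidic intermediate and returns to the route at 10.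

**Step 3.** What may go wrong: O-alkylation or double alkylation of the dione, slow opening of the α-branched epoxide, or silyl migration to the C12 oxygen. Fallback, from 4 (and the (R)-enantiomer of 1, recovered when the resolution of step 1 is run with the L-tartrate) back to 6: silylation of that alcohol gives (R)-tert-butyl(dimethyl)(pent-1-en-3-yloxy)silane F2. Oxidative radical addition–cyclisation of 4 onto F2 with (NH4)2Ce(NO3)6 and NaHCO3 in MeCN at 0 °C then forms the C10–C11 and O–C12 bonds directly. This gives 6 together with its C2 epimer, (2R)-2-[(1R)-1-(TBSO)propyl]-2,3,5,6-tetrahydro-4H-cyclopenta[b]furan-4-one F3, which is removed by chromatography. The price is a separation in place of the stereospecific epoxide opening.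

**Step 4.** What may go wrong: low facial selectivity because the vinylogous ester carbonyl is deactivated and binds the catalyst poorly, or loss of the allylic alcohol by ionisation during work-up. Fallback, from 6 back to 8: unselective 1,2-reduction with i-Bu2AlH at −78 °C gives 7 and its epimer (2S,4S)-2-[(1R)-1-(TBSO)propyl]-3,4,5,6-tetrahydro-2H-cyclopenta[b]furan-4-ol F4. Silylation of the crude mixture as in step 5 gives 8 and (2S,4S)-2-[(1R)-1-(TBSO)propyl]-4-(TIPSO)-3,4,5,6-tetrahydro-2H-cyclopenta[b]furan F5. The two diastereomers are separated on base-washed silica and 8 re-enters the route.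

**Step 7.** What may go wrong: translactonisation of the free C10 hydroxyl onto the lactone carbonyl across the ring (six-membered lactone, loss of ring B), or delivery of hydride to the wrong face. Fallback, from 10 directly to 12: ligated copper hydride hydrosilylation of the dialkyl ketone (Cu(OAc)2·H2O, DTBM-SEGPHOS, t-BuMe2SiH, toluene; the ligand enantiomer is matched to the 6R product on a trial scale). This forms the TBS ether in the reduction itself, so no free hydroxy lactone exists at any time; no new compound is involved.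

**Step 12.** What may go wrong: poor facial selectivity at the oxocarbenium ion if the conformational preferences of the eight-membered cation outweigh the two substituent effects, or loss of the TES group to the Lewis acid. Fallback, from 14 back to 18, using anchimeric assistance:
- Reductive acetylation of hydroxy lactone 14 itself (i-Bu2AlH, then Ac2O, pyridine, 4-(dimethylamino)pyridine) gives the diacetate (3S,5R,6R,8S)-6-(TBSO)-8-[(1R)-1-(TBSO)propyl]-5-(TIPSO)oxocane-2,3-diyl diacetate F6.
- Allenyltributylstannane and BF3·OEt2 then react through the bridged acetoxonium ion, which enforces 2,3-trans addition, to give (2R,3S,5R,6R,8S)-6-(TBSO)-8-[(1R)-1-(TBSO)propyl]-2-(prop-2-yn-1-yl)-5-(TIPSO)oxocan-3-yl acetate F7.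
- Methanolysis (K2CO3, MeOH) gives the alcohol (2R,3S,5R,6R,8S)-6-(TBSO)-8-[(1R)-1-(TBSO)propyl]-2-(prop-2-yn-1-yl)-5-(TIPSO)oxocan-3-ol F8, and silylation (Et3SiCl, imidazole) returns to 18.

**Step 21.** What may go wrong: slow substitution at C10 because the bromide must enter next to the cis TIPS ether, elimination instead of substitution, or participation of the ring B oxygen at C13 leading to retention or ring rearrangement. Fallback, from 28 back to 29: the diol is converted with ClCH2SO2Cl and pyridine at 0 °C into the bis(chloromethanesulfonate) (1S)-1-[(1R,3S,5R,6R,8R,10R)-5-[(chloromethanesulfonyl)oxy]-3-{(1R)-1-[(chloromethanesulfonyl)oxy]propyl}-6-(TIPSO)-2,9-dioxabicyclo[6.3.0]undecan-10-yl]-3-(trimethylsilyl)prop-2-yn-1-yl acetate F9. This is displaced with LiBr in THF–DMF at rt, an activation/displacement pair that works under milder, non-phosphine conditions and also inverts both centres.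

## Further compounds

F1 | step 6 | (2S,4R)-2-[(1R)-1-(TBSO)propyl]-4-(TIPSO)hexahydro-2H-cyclopenta[b]furan-3a,6a-diol (cis-diol, ring-fusion centres not assigned) | CC[C@@H](O[Si](C)(C)C(C)(C)C)[C@@H]1CC2(O)C(O)(O1)CC[C@H]2O[Si](C(C)C)(C(C)C)C(C)C
F2 | step 3 | (R)-tert-butyl(dimethyl)(pent-1-en-3-yloxy)silane | C=C[C@H](O[Si](C)(C)C(C)(C)C)CC
F3 | step 3 | (2R)-2-[(1R)-1-(TBSO)propyl]-2,3,5,6-tetrahydro-4H-cyclopenta[b]furan-4-one | CC[C@@H](O[Si](C)(C)C(C)(C)C)[C@H]1CC2=C(O1)CCC2=O
F4 | step 4 | (2S,4S)-2-[(1R)-1-(TBSO)propyl]-3,4,5,6-tetrahydro-2H-cyclopenta[b]furan-4-ol | CC[C@@H](O[Si](C)(C)C(C)(C)C)[C@@H]1CC2=C(O1)CC[C@@H]2O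
F5 | step 4 | (2S,4S)-2-[(1R)-1-(TBSO)propyl]-4-(TIPSO)-3,4,5,6-tetrahydro-2H-cyclopenta[b]furan | CC[C@@H](O[Si](C)(C)C(C)(C)C)[C@@H]1CC2=C(O1)CC[C@@H]2O[Si](C(C)C)(C(C)C)C(C)C
F0 | step 7 | none | none
F6 | step 12 | (3S,5R,6R,8S)-6-(TBSO)-8-[(1R)-1-(TBSO)propyl]-5-(TIPSO)oxocane-2,3-diyl diacetate (C2 epimers) | CC[C@@H](O[Si](C)(C)C(C)(C)C)[C@@H]1C[C@@H](O[Si](C)(C)C(C)(C)C)[C@H](O[Si](C(C)C)(C(C)C)C(C)C)C[C@H](OC(C)=O)C(OC(C)=O)O1
F7 | step 12 | (2R,3S,5R,6R,8S)-6-(TBSO)-8-[(1R)-1-(TBSO)propyl]-2-(prop-2-yn-1-yl)-5-(TIPSO)oxocan-3-yl acetate | CC[C@@H](O[Si](C)(C)C(C)(C)C)[C@@H]1C[C@@H](O[Si](C)(C)C(C)(C)C)[C@H](O[Si](C(C)C)(C(C)C)C(C)C)C[C@H](OC(C)=O)[C@@H](CC#C)O1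
F8 | step 12 | (2R,3S,5R,6R,8S)-6-(TBSO)-8-[(1R)-1-(TBSO)propyl]-2-(prop-2-yn-1-yl)-5-(TIPSO)oxocan-3-ol | CC[C@@H](O[Si](C)(C)C(C)(C)C)[C@@H]1C[C@@H](O[Si](C)(C)C(C)(C)C)[C@H](O[Si](C(C)C)(C(C)C)C(C)C)C[C@H](O)[C@@H](CC#C)O1
F9 | step 21 | (1S)-1-[(1R,3S,5R,6R,8R,10R)-5-[(chloromethanesulfonyl)oxy]-3-{(1R)-1-[(chloromethanesulfonyl)oxy]propyl}-6-(TIPSO)-2,9-dioxabicyclo[6.3.0]undecan-10-yl]-3-(trimethylsilyl)prop-2-yn-1-yl acetate | C[Si](C)(C)C#C[C@H](OC(C)=O)[C@H]1C[C@H]2O[C@H]([C@H](OS(=O)(=O)CCl)CC)C[C@@H](OS(=O)(=O)CCl)[C@H](O[Si](C(C)C)(C(C)C)C(C)C)C[C@H]2O1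
A1 | alternative 1 | furan | c1ccoc1
A2 | alternative 1 | 1,1,3,3-tetrabromoacetone | O=C(C(Br)Br)C(Br)Br
A3 | alternative 1 | meso-8-oxabicyclo[3.2.1]oct-6-en-3-one | O=C1C[C@H]2C=C[C@@H](C1)O2
A4 | alternative 2 | (2R,4R)-1-[tert-butyl(diphenyl)silyl]oxyhex-5-ene-2,4-diol | C=C[C@H](O)C[C@@H](O)CO[Si](c1ccccc1)(c1ccccc1)C(C)(C)C
A5 | alternative 2 | carbon monoxide | [C-]#[O+]
A6 | alternative 2 | all-cis 5-(tert-butyldiphenylsilyloxymethyl)tetrahydrofuro[3,2-b]furan-2(3H)-one | O=C1C[C@H]2O[C@@H](CO[Si](c3ccccc3)(c3ccccc3)C(C)(C)C)C[C@H]2O1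
A7 | alternative 3 | 5-bromo-3-(1-bromopropyl)-6-(TBSO)-10-ethynyl-2,9-dioxabicyclo[6.4.0]dodecan-11-ol (configured as in the SMILES) | C#C[C@H]1[C@@H](O)C[C@H]2O[C@H]([C@@H](Br)CC)C[C@H](Br)[C@H](O[Si](C)(C)C(C)(C)C)C[C@H]2O1
A8 | alternative 3 | 9-O-tert-butyldimethylsilyl ether of the target | C#C[C@@H](Br)[C@H]1C[C@H]2O[C@H]([C@@H](Br)CC)C[C@H](Br)[C@H](O[Si](C)(C)C(C)(C)C)C[C@H]2O1
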